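**Loss first.** Count the loss. Target decays once made, so its peak stands where gain meets loss.

| setting | south | west | flask |
|---|---|---|---|
| substrate | 0.11 M | 0.22 M | 0.11 M |
| coupling partner | 0.116 M | 0.116 M | 0.116 M |
| free catalyst | 0.22 mM | 0.22 mM | 0.22 mM |
| remark | the very flask that is asked about, followed so far | run made earlier |  |
| time |  |  | 15 d |

- south (time / d: target / %, substrate / %): 0.500: 33.7, 64.5; 0.833: 43.7, 53.3; 1.25: 50.2, 45.3; 2.08: 52.9, 38.0; 3.00: 50.5, 35.1
- west (time / d: target / %, substrate / %): 0.500: 28.7, 70.9; 1.04: 34.5, 62.1; 2.50: 32.3, 59.6; 5.00: 24.2, 60.0; 10.0: 14.4, 60.3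

(scatter of a reading: 0.3 percentage points)

1. time up to 15 d at which target stands highest
2. the amount of target, in percent of the substrate charged, at that time
3. earliest time at which at least nineteen twentieths of that best amount are there, in d
4. latest time at which they still are, in d

**Loss constant.** Read the west run first. From 2.50 d its substrate barely moves, 59.6% to 60.3%, so target there is nearly pure decay. Its last two readings give 0.104 d⁻¹, the fraction of target lost per day: the loss constant. That is a half-life of 6.68 d.

**Bound below.** Now take the south run, this flask so far. Its highest reading is 52.9% at 2.08 d. Subtract two standard deviations: 52.3%.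

**Bound above.** Grow the last south reading back at the loss constant. Coupling only adds, so at 2.08 d target stood below 55.6%.

**Tighter bracket.** Gain is the fall of substrate; loss is the constant times c(target), here 0.0549 d⁻¹ of the charge. Substrate fell 0.0880 d⁻¹ before that reading and 0.0315 d⁻¹ after it. The crossing lies near that reading, where the top is flat. So add two standard deviations: 53.5%.

**The forecast.** It gives 53% at 2.05 d, from “Target peaks when this rate equals” the loss, inside my bracket. Its band runs from 1.26 d to 3.06 d.

**The flask.** Target peaks at 52.8% at 2.01 d, inside the bracket. The band runs from 1.27 d to 3.13 d.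

    coupling partner + free catalyst ⇌ catalyst intermediate A (K = 16.0 M⁻¹, k = 910 M⁻¹ min⁻¹)
    catalyst intermediate A ⇌ by-product + catalyst intermediate B (K = 0.110 M, k = 25.0 min⁻¹)
    substrate + catalyst intermediate B ⇌ catalyst intermediate C (K = 510 M⁻¹, k = 4.00 M⁻¹ min⁻¹)
    catalyst intermediate C → free catalyst + target (k = 63.0 min⁻¹)
    2 coupling partner → homo dimer (k = 0.00460 M⁻¹ min⁻¹)
    target → over-reaction product (k = 7.40 × 10⁻⁵ min⁻¹)

**What stands.** In this flask at 0.444 d, substrate has a half-life of 1.0 d by the forward coupling step, against 6.68 d from the loss constant. Coupling partner, the limiting reagent, stands at 4.80% of its charge at 2.01 d and 0% at 15.0 d. Over the 13.0 d after the peak, the constant gives 13.7%, and this flask holds 14.6%. The neighbour charged with 0.046 M of coupling partner peaks at 33.8% and holds 7.95% at 15.0 d; at the loss constant, that fall takes 13.9 d.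

The data were computed with made-up constants; noise was put on by code.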